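**Retrosynthetic overview** (ring A = benzene ring, ring B = pyran ring, ring C = cyclohexane ring)
- Target 21 ⇐ chromanone 19: a temporary C4 carbonyl is removed by reduction and dehydration, which installs C3=C4.
- 19 ⇐ methyl ketone 11 + aryl ketone enol silane 15 in one flask: catalyst-controlled Mukaiyama aldol (C2–C3, sets C2), desilylation, oxidation of the catechol to the o-quinone, 6-endo oxa-Michael addition (O1–C8a). Ring B is formed last, between finished rings A and C.
- Enabling feature: C4 of ring B is benzylic, so a carbonyl there turns C3 into an enol-silane nucleophile. With the C5/C6 catechol of ring A at the o-quinone level, the unsubstituted C8a (para to the C6 oxygen, ortho to C4a) is the β-carbon of two enones and accepts O1 without a leaving group.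
- 11 ⇐ octalone 7 (ozonolysis, Peterson methylenation, MeLi) ⇐ 2,6-dimethylcyclohexanone + methyl vinyl ketone (auxiliary-controlled Michael addition, then Robinson annulation that sets the trans ring methyls of ring C).
- 15 ⇐ 1-(2-hydroxy-5-methoxyphenyl)ethanone (bromination, hydroxylation, silylation).

Key step: step 10

Assumption: the (S)-amine is taken to direct the Michael addition of the 2,6-dimethyl imine in the same sense as for 2-methylcyclohexanone (R at the new quaternary carbon), and the enantiomer of the confined acid used in step 10 is the one that delivers the donor to the Re face of the carbonyl of 11; the antipodes would be used otherwise.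

**Step 1**
Reactants: 1 2,6-dimethylcyclohexanone (commercial cis/trans mixture); 2 (S)-1-phenylethylamine
Product: 3 (1S)-N-(2,6-dimethylcyclohexylidene)-1-phenylethanamine
Conditions: p-TsOH (cat.), toluene, reflux, Dean–Stark trap
Reagents that add atoms: none
Why: Acid-catalysed imine formation with azeotropic removal of water attaches the chiral controller for step 2, the ring stereocentres being still unset.

**Step 2**
Reactants: 3 (1S)-N-(2,6-dimethylcyclohexylidene)-1-phenylethanamine; 4 methyl vinyl ketone
Product: 6 (2R)-2,6-dimethyl-2-(3-oxobutyl)cyclohexan-1-one (epimers at C6), via imine adduct 5 (not isolated)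
Conditions: THF, rt; then aq. AcOH (10%), rt
Reagents that add atoms: water, O
Why: The secondary enamine tautomer of 3 should add to the enone in an aza-ene-like Michael addition of a chiral imine, the acceptor approaching the face anti to the phenyl group of the auxiliary, which sets the quaternary carbon (R); hydrolysis returns the amine, and the methyl-bearing α-carbon is left as an epimer mixture to be corrected in step 3.

**Step 3**
Reactants: 6 (2R)-2,6-dimethyl-2-(3-oxobutyl)cyclohexan-1-one
Product: 7 (4aR,8R)-4a,8-dimethyl-4,4a,5,6,7,8-hexahydronaphthalen-2(3H)-one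
Conditions: NaOMe, MeOH, reflux
Reagents that add atoms: none
Why: Robinson-type intramolecular aldol condensation under equilibrating base closes the enone ring and should epimerise C8 through the extended dienolate to the equatorial methyl, trans to the axial angular methyl (no 1,3-diaxial methyl/methyl contact), which fixes the trans relation of the two ring methyls.

**Step 4**
Reactants: 7 (4aR,8R)-4a,8-dimethyl-4,4a,5,6,7,8-hexahydronaphthalen-2(3H)-one
Product: 8 3-[(1R,3R)-1,3-dimethyl-2-oxocyclohexyl]propanoic acid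
Conditions: O3, CH2Cl2/MeOH, −78 °C; then H2O2 (30%), HCO2H, rt
Reagents that add atoms: ozone, [O-][O+]=O; hydrogen peroxide, OO
Why: Ozonolysis of the enone with oxidative work-up cleaves C1=C8a to the ring ketone and, after loss of C1 as CO2, the propanoic acid chain; the non-basic conditions should leave the stereocentre α to the new ketone as set in step 3.

**Step 5**
Reactants: 8 3-[(1R,3R)-1,3-dimethyl-2-oxocyclohexyl]propanoic acid
Product: 10 3-[(1R,3R)-1,3-dimethyl-2-methylidenecyclohexyl]propanoic acid, via hydroxysilane acid 9 (not isolated)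
Conditions: TMSCH2Li, CeCl3, THF, −78 to 0 °C; then aq. HCl, rt
Reagents that add atoms: (trimethylsilyl)methyllithium, C[Si](C)(C)C[Li]
Why: The weakly basic organocerium reagent should add to the hindered, enolisable ketone of the carboxylate without epimerising the adjacent methyl-bearing carbon, and acid then eliminates the β-hydroxysilane to the exocyclic alkene (Peterson olefination), both ring stereocentres being untouched.

**Step 6**
Reactants: 10 3-[(1R,3R)-1,3-dimethyl-2-methylidenecyclohexyl]propanoic acid
Product: 11 4-[(1R,3R)-1,3-dimethyl-2-methylidenecyclohexyl]butan-2-one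
Conditions: MeLi (2.5 equiv), Et2O, 0 °C to rt; inverse quench into aq. HCl
Reagents that add atoms: methyllithium, C[Li]
Why: Methyllithium adds to the lithium carboxylate to give a geminal dialkoxide that collapses to the methyl ketone only on acidic quench (conversion of a carboxylic acid into a methyl ketone with MeLi).

**Step 7**
Reactants: 12 1-(2-hydroxy-5-methoxyphenyl)ethanone
Product: 13 1-(3-bromo-2-hydroxy-5-methoxyphenyl)ethanone
Conditions: Br2, NaOAc, AcOH, rt
Reagents that add atoms: bromine, BrBr
Why: Electrophilic aromatic bromination should go ortho to the free hydroxyl, whose para position is blocked by the methoxy group.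

**Step 8**
Reactants: 13 1-(3-bromo-2-hydroxy-5-methoxyphenyl)ethanone
Product: 14 1-(2,3-dihydroxy-5-methoxyphenyl)ethanone
Conditions: NaOH (aq), CuSO4 (cat.), reflux under N2; then HCl
Reagents that add atoms: sodium hydroxide, [Na+].[OH-]
Why: Copper-catalysed hydroxylation of the aryl bromide in hot aqueous base (Ullmann-type hydroxylation of an o-bromophenol) installs the second phenol ortho to the first.

**Step 9**
Reactants: 14 1-(2,3-dihydroxy-5-methoxyphenyl)ethanone
Product: 15 triethyl({1-[5-methoxy-2,3-bis(triethylsilyloxy)phenyl]ethenyl}oxy)silane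
Conditions: Et3SiOTf (3.3 equiv), Et3N, CH2Cl2, 0 °C
Reagents that add atoms: triethylsilyl trifluoromethanesulfonate, CC[Si](CC)(CC)OS(=O)(=O)C(F)(F)F
Why: Silyl triflate and amine base silylate both phenols and convert the methyl ketone into its silyl enol ether in one operation (soft enolisation).

**Step 10**
Reactants: 11 4-[(1R,3R)-1,3-dimethyl-2-methylidenecyclohexyl]butan-2-one; 15 triethyl({1-[5-methoxy-2,3-bis(triethylsilyloxy)phenyl]ethenyl}oxy)silane
Product: 19 (2S)-2-{2-[(1R,3R)-1,3-dimethyl-2-methylidenecyclohexyl]ethyl}-5,6-dihydroxy-8-methoxy-2-methyl-2,3-dihydro-4H-chromen-4-one, via aldol silyl ether 16 (not isolated), via hydroxy ketone catechol 17 (not isolated), via acyl-o-quinone 18 (not isolated)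
Conditions: chiral confined BINOL-derived imidodiphosphorimidate Brønsted acid (2 mol%), toluene, −40 °C; then Et3N·3HF, MeCN, 0 °C to rt; then PhI(OAc)2 (1 equiv), 0 °C
Reagents that add atoms: none
Why: Proposed new method: 15 silylates the confined acid, and the silylium–imidodiphosphorimidate ion pair activates the unhindered methyl ketone of 11 as an O-silyl oxocarbenium ion that the enol-silane carbon (future C3) attacks at C2, silyl transfer closing the cycle; the closest known reaction type is the confined-acid-catalysed Mukaiyama aldol addition of silyl ketene acetals to simple methyl alkyl ketones, and the new element is an aryl ketone enol silane as donor. Et3N·3HF then removes the three silyl groups, PhI(OAc)2 oxidises the freed C5/C6 catechol to o-quinone 18, and the tertiary hydroxyl O1 adds to C8a, the β-carbon of both the C5 quinone carbonyl and the C4 aryl ketone, in a 6-endo-trig oxa-Michael addition that closes ring B, after which enolisation returns the catechol (the same event as the known oxidative lactonisation of hydroxycinnamic acids through their o-quinones). The only new stereocentre, C2 (S), is set in the aldol stage by the chiral anion, which should direct the donor to the Re face of the ketone by telling the methyl group from the CH2CH2 chain; the remote centres of ring C exert no control and the later stages do not touch C2. The step needs chemoselectivity for the enol-silane carbon over arene carbon C7 and for the methyl ketone over the 1,1-disubstituted alkene, secured by the higher nucleophilicity of the enol silane and by the absence of free protons while silylium carries the chain, and regioselectivity for C8a over C7 in the ring closure, secured by ring size (only C8a gives a six-membered ring) and by its double activation.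

**Step 11**
Reactants: 19 (2S)-2-{2-[(1R,3R)-1,3-dimethyl-2-methylidenecyclohexyl]ethyl}-5,6-dihydroxy-8-methoxy-2-methyl-2,3-dihydro-4H-chromen-4-one
Product: 21 (2S)-2-{2-[(1R,3R)-1,3-dimethyl-2-methylidenecyclohexyl]ethyl}-8-methoxy-2-methyl-2H-chromene-5,6-diol, via chroman-4-ol 20 (not isolated)
Conditions: NaBH4, MeOH, 0 °C to rt; aqueous work-up; then PPTS (cat.), toluene, 60 °C, dilute
Reagents that add atoms: none
Why: Hydride reduction of the aryl ketone followed by acid-catalysed E1 dehydration of the benzylic alcohol, whose cation is stabilised by O1 and the C5 hydroxyl, should install the conjugated C3=C4 bond, while C2 is not involved and the weak acid should leave the exocyclic alkene alone.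

**Compound list**
1 | 2,6-dimethylcyclohexanone (cis/trans mixture) | CC1CCCC(C)C1=O | starting material
2 | (S)-1-phenylethylamine | C[C@H](N)c1ccccc1 | starting material
3 | (1S)-N-(2,6-dimethylcyclohexylidene)-1-phenylethanamine | C[C@H](N=C1C(C)CCCC1C)c1ccccc1 | intermediate
4 | methyl vinyl ketone (but-3-en-2-one) | C=CC(C)=O | starting material
5 | 4-[(1R)-1,3-dimethyl-2-{[(1S)-1-phenylethyl]imino}cyclohexyl]butan-2-one (epimers at C3) | C[C@H](N=C1C(C)CCC[C@]1(C)CCC(C)=O)c1ccccc1 | intermediate
6 | (2R)-2,6-dimethyl-2-(3-oxobutyl)cyclohexan-1-one (epimers at C6) | O=C1C(C)CCC[C@]1(C)CCC(C)=O | intermediate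
7 | (4aR,8R)-4a,8-dimethyl-4,4a,5,6,7,8-hexahydronaphthalen-2(3H)-one | O=C2C=C1[C@H](C)CCC[C@]1(C)CC2 | intermediate
8 | 3-[(1R,3R)-1,3-dimethyl-2-oxocyclohexyl]propanoic acid | O=C1[C@H](C)CCC[C@]1(C)CCC(=O)O | intermediate
9 | 3-[(1R,3R)-2-hydroxy-1,3-dimethyl-2-(trimethylsilylmethyl)cyclohexyl]propanoic acid (carbinol carbon undefined; present as its salt) | C[Si](C)(C)CC1(O)[C@H](C)CCC[C@]1(C)CCC(=O)O | intermediate
10 | 3-[(1R,3R)-1,3-dimethyl-2-methylidenecyclohexyl]propanoic acid | C=C1[C@H](C)CCC[C@]1(C)CCC(=O)O | intermediate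
11 | 4-[(1R,3R)-1,3-dimethyl-2-methylidenecyclohexyl]butan-2-one | C=C1[C@H](C)CCC[C@]1(C)CCC(C)=O | intermediate
12 | 1-(2-hydroxy-5-methoxyphenyl)ethanone | CC(=O)c1cc(OC)ccc1O | starting material
13 | 1-(3-bromo-2-hydroxy-5-methoxyphenyl)ethanone | CC(=O)c1cc(OC)cc(Br)c1O | intermediate
14 | 1-(2,3-dihydroxy-5-methoxyphenyl)ethanone | CC(=O)c1cc(OC)cc(O)c1O | intermediate
15 | triethyl({1-[5-methoxy-2,3-bis(triethylsilyloxy)phenyl]ethenyl}oxy)silane | C=C(O[Si](CC)(CC)CC)c1cc(OC)cc(O[Si](CC)(CC)CC)c1O[Si](CC)(CC)CC | intermediate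
16 | (3S)-5-[(1R,3R)-1,3-dimethyl-2-methylidenecyclohexyl]-1-[5-methoxy-2,3-bis(triethylsilyloxy)phenyl]-3-methyl-3-(triethylsilyloxy)pentan-1-one | C=C1[C@H](C)CCC[C@]1(C)CC[C@@](O[Si](CC)(CC)CC)(C)CC(=O)c1cc(OC)cc(O[Si](CC)(CC)CC)c1O[Si](CC)(CC)CC | intermediate
17 | (3S)-1-(2,3-dihydroxy-5-methoxyphenyl)-5-[(1R,3R)-1,3-dimethyl-2-methylidenecyclohexyl]-3-hydroxy-3-methylpentan-1-one | C=C1[C@H](C)CCC[C@]1(C)CC[C@@](O)(C)CC(=O)c1cc(OC)cc(O)c1O | intermediate
18 | 3-{(3S)-5-[(1R,3R)-1,3-dimethyl-2-methylidenecyclohexyl]-3-hydroxy-3-methylpentanoyl}-5-methoxycyclohexa-3,5-diene-1,2-dione | C=C1[C@H](C)CCC[C@]1(C)CC[C@@](O)(C)CC(=O)C1=CC(OC)=CC(=O)C1=O | intermediate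
19 | (2S)-2-{2-[(1R,3R)-1,3-dimethyl-2-methylidenecyclohexyl]ethyl}-5,6-dihydroxy-8-methoxy-2-methyl-2,3-dihydro-4H-chromen-4-one | C=C1[C@H](C)CCC[C@]1(C)CC[C@@]1(C)CC(=O)c2c(O)c(O)cc(OC)c2O1 | intermediate
20 | (2S)-2-{2-[(1R,3R)-1,3-dimethyl-2-methylidenecyclohexyl]ethyl}-8-methoxy-2-methyl-3,4-dihydro-2H-chromene-4,5,6-triol (epimers at C4) | C=C1[C@H](C)CCC[C@]1(C)CC[C@@]1(C)CC(O)c2c(O)c(O)cc(OC)c2O1 | intermediate
21 | (2S)-2-{2-[(1R,3R)-1,3-dimethyl-2-methylidenecyclohexyl]ethyl}-8-methoxy-2-methyl-2H-chromene-5,6-diol | C=C1[C@H](C)CCC[C@]1(C)CC[C@@]1(C)C=Cc2c(O)c(O)cc(OC)c2O1 | target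

**Step count**
Total: 11 steps. Longest linear sequence: 8 steps (steps 1 to 6, then 10 and 11).

**Steps most likely to fail**

1. Step 10 (Proposed new method). The bulky aryl enol silane may turn over slowly in the confined catalyst or add with poor facial selectivity, so that C2 epimers form. The fallback uses known chemistry, sets out from 11 and comes back at 17.
 - With the same acid class and the small donor 1-(tert-butyldimethylsilyloxy)-1-methoxyethene, the donor class on which this ketone aldol is established, 11 should give methyl (3S)-3-(tert-butyldimethylsilyloxy)-5-[(1R,3R)-1,3-dimethyl-2-methylidenecyclohexyl]-3-methylpentanoate F1.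
 - MeNHOMe·HCl and i-PrMgCl convert it into (3S)-3-(tert-butyldimethylsilyloxy)-5-[(1R,3R)-1,3-dimethyl-2-methylidenecyclohexyl]-N-methoxy-N,3-dimethylpentanamide F2.
 - The arene is brought in as an aryllithium. Dakin oxidation (H2O2, NaOH) of commercial 3-bromo-2-hydroxy-5-methoxybenzaldehyde gives 3-bromo-5-methoxybenzene-1,2-diol F3, and MOMCl with i-Pr2NEt gives 1-bromo-5-methoxy-2,3-bis(methoxymethoxy)benzene F4.
 - Bromine–lithium exchange (n-BuLi, THF, −78 °C) followed by addition of F2 gives (3S)-3-(tert-butyldimethylsilyloxy)-5-[(1R,3R)-1,3-dimethyl-2-methylidenecyclohexyl]-1-[5-methoxy-2,3-bis(methoxymethoxy)phenyl]-3-methylpentan-1-one F5.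
 - Removal of the methoxymethyl groups (ZnBr2, n-PrSH) and of the silyl group (Et3N·3HF) returns to 17, which is oxidised with PhI(OAc)2 as in step 10 to 19.

2. Step 11. Hydride delivery to the hydrogen-bonded C4 carbonyl may be slow, base may open ring B by retro-oxa-Michael reaction with loss of C2 integrity, and the benzylic cation may oligomerise during dehydration. The fallback sets out from 19 and comes back at 21.
 - Ac2O and pyridine give (2S)-2-{2-[(1R,3R)-1,3-dimethyl-2-methylidenecyclohexyl]ethyl}-8-methoxy-2-methyl-4-oxo-3,4-dihydro-2H-chromene-5,6-diyl diacetate F6, in which the carbonyl is no longer chelated and no phenoxide can form.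
 - Luche reduction (NaBH4, CeCl3, MeOH, −20 °C) gives (2S)-2-{2-[(1R,3R)-1,3-dimethyl-2-methylidenecyclohexyl]ethyl}-4-hydroxy-8-methoxy-2-methyl-3,4-dihydro-2H-chromene-5,6-diyl diacetate F7.
 - Neutral syn-elimination with the Burgess reagent gives (2S)-2-{2-[(1R,3R)-1,3-dimethyl-2-methylidenecyclohexyl]ethyl}-8-methoxy-2-methyl-2H-chromene-5,6-diyl diacetate F8.
 - K2CO3 in MeOH under argon removes the acetates and gives 21.

3. Step 5. Addition to the doubly flanked carbonyl may fail through enolisation, with epimerisation of the adjacent methyl-bearing carbon, or the elimination may give the endocyclic alkene isomer. The fallback sets out from 8 and comes back at 10.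
 - Esterification with Me3SiCHN2 in MeOH/toluene gives methyl 3-[(1R,3R)-1,3-dimethyl-2-oxocyclohexyl]propanoate F9.
 - The non-basic Takai–Lombardo methylenation (Zn, CH2Br2, TiCl4, THF/CH2Cl2) gives methyl 3-[(1R,3R)-1,3-dimethyl-2-methylidenecyclohexyl]propanoate F10.
 - LiOH in THF/water returns 10.

**Further compounds**
F1 | step 10 | methyl (3S)-3-(tert-butyldimethylsilyloxy)-5-[(1R,3R)-1,3-dimethyl-2-methylidenecyclohexyl]-3-methylpentanoate | C=C1[C@H](C)CCC[C@]1(C)CC[C@@](O[Si](C)(C)C(C)(C)C)(C)CC(=O)OC
F2 | step 10 | (3S)-3-(tert-butyldimethylsilyloxy)-5-[(1R,3R)-1,3-dimethyl-2-methylidenecyclohexyl]-N-methoxy-N,3-dimethylpentanamide | C=C1[C@H](C)CCC[C@]1(C)CC[C@@](O[Si](C)(C)C(C)(C)C)(C)CC(=O)N(C)OC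
F3 | step 10 | 3-bromo-5-methoxybenzene-1,2-diol | COc1cc(O)c(O)c(Br)c1
F4 | step 10 | 1-bromo-5-methoxy-2,3-bis(methoxymethoxy)benzene | COCOc1cc(OC)cc(Br)c1OCOC
F5 | step 10 | (3S)-3-(tert-butyldimethylsilyloxy)-5-[(1R,3R)-1,3-dimethyl-2-methylidenecyclohexyl]-1-[5-methoxy-2,3-bis(methoxymethoxy)phenyl]-3-methylpentan-1-one | C=C1[C@H](C)CCC[C@]1(C)CC[C@@](O[Si](C)(C)C(C)(C)C)(C)CC(=O)c1cc(OC)cc(OCOC)c1OCOC
F6 | step 11 | (2S)-2-{2-[(1R,3R)-1,3-dimethyl-2-methylidenecyclohexyl]ethyl}-8-methoxy-2-methyl-4-oxo-3,4-dihydro-2H-chromene-5,6-diyl diacetate | C=C1[C@H](C)CCC[C@]1(C)CC[C@@]1(C)CC(=O)c2c(OC(C)=O)c(OC(C)=O)cc(OC)c2O1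
F7 | step 11 | (2S)-2-{2-[(1R,3R)-1,3-dimethyl-2-methylidenecyclohexyl]ethyl}-4-hydroxy-8-methoxy-2-methyl-3,4-dihydro-2H-chromene-5,6-diyl diacetate (epimers at C4) | C=C1[C@H](C)CCC[C@]1(C)CC[C@@]1(C)CC(O)c2c(OC(C)=O)c(OC(C)=O)cc(OC)c2O1
F8 | step 11 | (2S)-2-{2-[(1R,3R)-1,3-dimethyl-2-methylidenecyclohexyl]ethyl}-8-methoxy-2-methyl-2H-chromene-5,6-diyl diacetate | C=C1[C@H](C)CCC[C@]1(C)CC[C@@]1(C)C=Cc2c(OC(C)=O)c(OC(C)=O)cc(OC)c2O1
F9 | step 5 | methyl 3-[(1R,3R)-1,3-dimethyl-2-oxocyclohexyl]propanoate | O=C1[C@H](C)CCC[C@]1(C)CCC(=O)OC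
F10 | step 5 | methyl 3-[(1R,3R)-1,3-dimethyl-2-methylidenecyclohexyl]propanoate | C=C1[C@H](C)CCC[C@]1(C)CCC(=O)OC
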